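## The problem

Target 12 is (S)-2-(3,4-dimethoxyphenyl)-5,7,8-trimethoxychroman-4-one, a flavanone. Ring A (the benzo ring: methoxy groups at C5, C7 and C8, hydrogen at C6) is fused through C4a–C8a to ring C (O1, C2, C3 and the C4 carbonyl), and ring B, a 3,4-dimethoxyphenyl group, sits on C2. The only stereocentre is C2 (S); nothing else in the molecule can relay chirality to it, so a reagent or catalyst has to set it. C2 is benzylic, bound to O1 and β to the ketone, so once the carbonyl is present base (and strong acid) can open ring C to the 2'-hydroxychalcone and racemise the compound. The ketone should therefore arrive late and under neutral conditions. Ring A carries four oxygens in a 1,2,3,5 pattern, and one of them (O1, on C8a next to the C8 methoxy group) must be told apart from three methyl ethers. Both arenes are electron-rich (ring A has a para pair of methoxy groups at C5 and C8), so strong oxidants and electrophiles are tolerated only when they are directed to one site. The enabling feature is that O1–C8a=C4a–C4 is the hetero-diene of an ortho-quinone methide of ring A, stabilised by the C5 and C7 methoxy groups, while C2=C3 with ring B is a para-alkoxystyrene. Ring C without its carbonyl oxygen is thus a [4+2] adduct, and C4, benzylic to ring A, can be oxygenated afterwards.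

## Retrosynthesis

**12 to 11.** The C4 carbonyl is taken back to the secondary alcohol of flavan-4-ol 11. A neutral oxidation of a benzylic alcohol is the mildest way to create the ketone and keeps base away from the finished flavanone. Both C4 epimers of 11 serve, so no stereocontrol is asked at C4.

**11 to 10.** The C4–O bond is cut, leaving chroman 10. C4–H is the most hydridic C–H bond of 10, because the derived cation is the O-alkylated quinone methide of ring A. The forward step must prefer C4–H over C2–H and must trap the cation with water before it loses a proton from C3.

**10 to 7 and 8 (through 9).** The C3–C4 and O1–C2 bonds are cut together, a retro-hetero-Diels–Alder reaction. This gives salicyl alcohol 7, the precursor of quinone methide 9, and 3,4-dimethoxystyrene 8. Cutting only O1–C2 (an oxa-Michael closure of a chalcone) would form the stereocentre under the basic, reversible conditions the target does not tolerate. Cutting C4–C4a (a Friedel–Crafts closure) would raise a regiochemical question on ring A. The [4+2] cut removes ring C and the stereocentre in one convergent step and leaves two achiral, simple pieces. The forward reaction needs head-to-tail regiochemistry, which polarity supplies, and facial control at C2, which a chiral acid bound to the quinone methide oxygen has to supply.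

**7 to 6.** The hydroxymethyl group is taken back to the aldehyde of salicylaldehyde 6. The aldehyde is the stable, storable form of this carbon; the forward reduction has to be gentle because 7 ionises easily.

**6 to 4 (through 5).** The O–H of 6 is traced to an O–CH3 bond in tetramethoxybenzaldehyde 4. Removing one methyl group next to the carbonyl through boron chelate 5 is the shortest way to differentiate O1. It asks that, of the two ortho ethers, the one flanked by the C3 methoxy group is cleaved.

**4 to 2 (through 3).** The aryl–CHO bond is cut. Tetramethoxybenzene 2 has a single kind of ring C–H, activated by three methoxy groups, so formylation through iminium salt 3 can give only one aldehyde.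

**2 to 1.** One O–CH3 bond is cut, leading to commercial 3,4,5-trimethoxyphenol 1. Compound 8 is also commercial.

## Roads not taken

**Alternative 1:** one-carbon insertion through a siloxycyclopropane.
- Cut: C3 is removed. The target is seen as the homologue of benzofuranone A3, whose silyl enol ether is siloxybenzofuran A2.
- Forward key step: a chiral zinc carbenoid from Et2Zn and CH2I2 adds methylene across the enol-ether double bond of A2 to give cyclopropane A1. Opening the shared bond of A1 would expand the five-membered ring and give 12 with the ketone in place.
- Merits: no late C–H oxidation is needed. This is a real advantage over the chosen plan, which spends two steps on the C4 oxidation level.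
- Weak points:
  - Enantioselective methylene transfer is dependable when a hydroxyl group anchors the carbenoid. A2 offers none, and its double bond is tetrasubstituted and part of an aromatic furan.
  - The ring opening must break the internal bond and protonate the aryl-bearing carbon. The configuration of C2 therefore depends on the steric course of a protonolysis, not on the cyclopropanation alone.
  - Cleavage of the external bond would leave the five-membered ring intact.
  - A3 needs the same differentiated ring A phenol as the chosen route, so nothing is saved there.
- Comparison: the chosen plan offers a C2–H and a C2–O bond that, once formed, are not touched again, and a convergent union of two simple pieces.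

**Alternative 2:** quinone umpolung.
- Cut: O1–C8a.
- Forward key step: Ag2O oxidises acylhydroquinone A5 to acylquinone A6. Its secondary hydroxyl adds to C8a, and reduction with Na2S2O4 returns the hydroquinone as dihydroxyflavanone A4.
- Merits: the stereocentre of A5 can be set by a well-established asymmetric aldol or ketone reduction, and its C–O bond is never broken. Absolute stereocontrol is therefore more secure than in the chosen plan.
- Weak points:
  - A4 still needs two phenols methylated. The C5 hydroxyl is chelated to the C4 carbonyl and responds only to base and heat, the conditions under which flavanones open to chalcones and racemise.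
  - The β-hydroxy ketone A5 is prone to dehydration.
  - The hydroquinone needs its own protecting-group traffic.
- Comparison: the chosen plan carries all five methyl ethers from the start and exposes the flavanone to no base. Against the better stereocontrol of this road it sets a known reduction–Mitsunobu fallback to the same chroman 10.

**Alternative 3:** carbonylative three-component annulation.
- Cut: C4a–C4, C4–C3 and O1–C2.
- Forward key step: iodophenol A8, carbon monoxide and alkyne A9 combine under PdCl2(PPh3)2 and Et2NH to give flavone A7. An enantioselective reduction of the C2=C3 bond would then give 12.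
- Merits: it is highly convergent, the C4 oxidation level is correct from the outset, and enantioselective hydrogenation of flavones is arguably closer precedent for the stereo-defining step than exists for the chosen key step.
- Weak points:
  - A8 requires ortho-iodination of a phenol that is itself not a simple commercial compound, with the para position open.
  - Closure to the five-membered aurone competes in the carbonylation.
  - Hydrogenation of flavones tends to run on to the flavanol, so a re-oxidation is added.
  - The C5 methoxy group peri to the carbonyl and the electron-rich rings make the enone a poor acceptor.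
- Comparison: the chosen plan forms the stereocentre in the ring-forming step, needs neither carbon monoxide nor an aryl iodide, and builds ring A from 1 by a formylation whose position is unambiguous.

Key step: step 5

Remarks on the chemistry:
- Chroman numbering (O1, C2–C4, C4a, C5–C8, C8a) is used for 9–12.
- Assumption: the sense of induction of the phosphoramide in step 5 cannot be predicted with confidence for this substrate pair. The catalyst enantiomer that favours the (S)-chroman is the one used.
- Assumption: in step 3 the ortho ether flanked by a second methoxy group is taken to be the one BCl3 cleaves. The position of the free hydroxyl would be confirmed before the material is carried on.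

## Route

Step 1
Reactants: 1 3,4,5-trimethoxyphenol
Product: 2 1,2,3,5-tetramethoxybenzene
Conditions: MeI, K2CO3, acetone, reflux
Reagents that add atoms: iodomethane, CI
Why: Williamson ether synthesis on the phenoxide; the phenol is the only acidic site and the product is symmetrical, so no selectivity question arises.

Step 2
Reactants: 2 1,2,3,5-tetramethoxybenzene
Product: 4 2,3,4,6-tetramethoxybenzaldehyde, via aryl iminium chloride 3 (not isolated)
Conditions: POCl3, DMF, 0 °C to 60 °C; then ice-water
Reagents that add atoms: N,N-dimethylformamide, CN(C)C=O; water, O
Why: Vilsmeier–Haack formylation; the two ring C–H positions of 2 are equivalent and each is ortho or para to three methoxy groups, so a single aldehyde should result after hydrolysis of iminium salt 3.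

Step 3
Reactants: 4 2,3,4,6-tetramethoxybenzaldehyde
Product: 6 2-hydroxy-3,4,6-trimethoxybenzaldehyde, via aryloxydichloroborane 5 (not isolated)
Conditions: BCl3 (1.1 equiv), CH2Cl2, −78 °C to 0 °C; then H2O
Reagents that add atoms: none
Why: Chelation-controlled Lewis acid demethylation of an aryl methyl ether ortho to a carbonyl group; BCl3 bridges the aldehyde oxygen and an ortho ether oxygen and chloride removes the methyl group. Of the two ortho ethers the C2 methoxy group, wedged between the formyl and the C3 methoxy group and twisted out of the ring plane, is the more basic and more strained and should be the one cleaved, as in Lewis acid demethylation of the analogous 2,3,4,6-tetramethoxyaryl ketones; chelate 5 is hydrolysed on work-up.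

Step 4
Reactants: 6 2-hydroxy-3,4,6-trimethoxybenzaldehyde
Product: 7 2-(hydroxymethyl)-3,5,6-trimethoxyphenol
Conditions: NaBH4, THF/MeOH, 0 °C; pH 7 phosphate buffer work-up
Reagents that add atoms: none
Why: NaBH4 reduction of an aldehyde; low temperature, short contact time and a neutral buffered work-up are meant to keep the electron-rich salicyl alcohol from ionising, and 7 is used at once without chromatography on acidic silica.

Step 5
Reactants: 7 2-(hydroxymethyl)-3,5,6-trimethoxyphenol; 8 3,4-dimethoxystyrene (4-ethenyl-1,2-dimethoxybenzene)
Product: 10 (S)-2-(3,4-dimethoxyphenyl)-5,7,8-trimethoxychroman, via ortho-quinone methide 9 (not isolated)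
Conditions: 3,3'-bis(2,4,6-triisopropylphenyl)-1,1'-binaphthyl-2,2'-diyl N-triflylphosphoramide (10 mol%, enantiomer chosen for the configuration of 10), 8 (3 equiv), 5 Å MS, CH2Cl2/toluene, −40 °C, slow addition of 7
Reagents that add atoms: none
Why: Inverse-electron-demand hetero-Diels–Alder reaction of an ortho-quinone methide generated in situ by a chiral Brønsted acid; the closest known reaction type is the N-triflylphosphoramide-catalysed asymmetric [4+2] cycloaddition of ortho-hydroxybenzyl alcohols with unfunctionalised styrenes. The acid ionises the benzylic alcohol of 7, helped by the methoxy groups ortho and para to the benzylic carbon, to quinone methide 9, which remains hydrogen-bonded or ion-paired through its oxygen to the chiral anion. The terminal CH2 of 8 then bonds to the methide carbon (C3–C4), and the developing C2 cation, stabilised by the para methoxy group of ring B, is captured by the quinone methide oxygen (O1–C2). Ring C therefore closes by an intermolecular, concerted but asynchronous [4+2] annulation, in the stepwise limit a six-membered closure of the phenolic oxygen on the C2 benzylic cation within the ion pair. C2 is the only new stereocentre and is under catalyst control: the 3,3'-aryl groups of the bound phosphoramide shield one face of the styrene-derived carbon as the C–O bond forms, and the catalyst antipode is chosen to give S. Regioselectivity (aryl on C2) follows from the matched polarity of the methide carbon and the styrene terminus. Chemoselectivity over self-alkylation at the nucleophilic C6–H of ring A and over cationic oligomerisation of 8 is sought by slow addition of 7, excess 8, low temperature and sieves that take up the water set free. The substrate itself contributes little to facial control, since the alkene has no hydrogen-bond donor, so the level of enantioselectivity rests on the strongly acidic, confined catalyst.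

Step 6
Reactants: 10 (S)-2-(3,4-dimethoxyphenyl)-5,7,8-trimethoxychroman
Product: 11 (2S)-2-(3,4-dimethoxyphenyl)-5,7,8-trimethoxychroman-4-ol (both C4 epimers)
Conditions: DDQ (1.2 equiv), CH2Cl2/pH 7 phosphate buffer (10:1), 0 °C
Reagents that add atoms: water, O
Why: DDQ benzylic C–H oxidation by hydride abstraction, the reaction used to oxygenate C4 of O-alkylated flavans; the C4 cation is the O-alkylated quinone methide of ring A, stabilised by O1 and the C5 and C7 methoxy groups, and is trapped by water. C2 is not involved, both C4 epimers are acceptable because C4 becomes sp2 in step 7, and any material oxidised further to the ketone is already 12.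

Step 7
Reactants: 11 (2S)-2-(3,4-dimethoxyphenyl)-5,7,8-trimethoxychroman-4-ol
Product: 12 (S)-2-(3,4-dimethoxyphenyl)-5,7,8-trimethoxychroman-4-one
Conditions: activated MnO2 (15 equiv), CH2Cl2, rt
Reagents that add atoms: none
Why: MnO2 oxidation of a benzylic alcohol under neutral heterogeneous conditions; no base or acid is present, so the flavanone should not open to the 2'-hydroxychalcone and the C2 configuration set in step 5 is retained.

## Compound list

1 | 3,4,5-trimethoxyphenol | COc1cc(O)cc(OC)c1OC | starting material
2 | 1,2,3,5-tetramethoxybenzene | COc1cc(OC)c(OC)c(OC)c1 | intermediate
3 | N-[(2,3,4,6-tetramethoxyphenyl)methylidene]-N-methylmethanaminium chloride | COc1cc(OC)c(C=[N+](C)C)c(OC)c1OC.[Cl-] | intermediate (not isolated)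
4 | 2,3,4,6-tetramethoxybenzaldehyde | COc1cc(OC)c(C=O)c(OC)c1OC | intermediate
5 | dichloro(2-formyl-3,5,6-trimethoxyphenoxy)borane | COc1cc(OC)c(C=O)c(OB(Cl)Cl)c1OC | intermediate (not isolated)
6 | 2-hydroxy-3,4,6-trimethoxybenzaldehyde | COc1cc(OC)c(C=O)c(O)c1OC | intermediate
7 | 2-(hydroxymethyl)-3,5,6-trimethoxyphenol | COc1cc(OC)c(CO)c(O)c1OC | intermediate
8 | 3,4-dimethoxystyrene (4-ethenyl-1,2-dimethoxybenzene) | C=Cc1ccc(OC)c(OC)c1 | starting material
9 | 2,3,5-trimethoxy-6-methylidenecyclohexa-2,4-dien-1-one | C=C1C(OC)=CC(OC)=C(OC)C1=O | intermediate (not isolated)
10 | (S)-2-(3,4-dimethoxyphenyl)-5,7,8-trimethoxychroman | COc1ccc([C@@H]2CCc3c(OC)cc(OC)c(OC)c3O2)cc1OC | intermediate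
11 | (2S)-2-(3,4-dimethoxyphenyl)-5,7,8-trimethoxychroman-4-ol, both C4 epimers | COc1ccc([C@@H]2CC(O)c3c(OC)cc(OC)c(OC)c3O2)cc1OC | intermediate
12 | (S)-2-(3,4-dimethoxyphenyl)-5,7,8-trimethoxychroman-4-one | COc1ccc([C@@H]2CC(=O)c3c(OC)cc(OC)c(OC)c3O2)cc1OC | target

## Step count and least certain steps

Total step count: 7. Longest linear sequence: 7 steps (1 to 12); 8 is purchased and enters in step 5.

**Step 5 (key step).**
- The most likely failure is poor facial selectivity when the C2–O bond forms, because the alkene offers the chiral anion no hydrogen-bond handle and the ion pair can loosen.
- Enantiopurity can also erode through reversible acid ionisation of the product's C2–O bond.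
- Material can be lost through self-alkylation of the quinone methide and cationic oligomerisation of the styrene.
- Fallback: it sets out from 6 and uses known chemistry throughout.
  - Claisen–Schmidt condensation of 6 with 3,4-dimethoxyacetophenone (KOH, EtOH) should give (E)-1-(3,4-dimethoxyphenyl)-3-(2-hydroxy-3,4,6-trimethoxyphenyl)prop-2-en-1-one F1.
  - Hydrogenation of the alkene (H2, Pd/C, EtOAc) should give 1-(3,4-dimethoxyphenyl)-3-(2-hydroxy-3,4,6-trimethoxyphenyl)propan-1-one F2.
  - CBS reduction ((S)-Me-CBS oxazaborolidine, BH3·SMe2, THF) should give (R)-1-(3,4-dimethoxyphenyl)-3-(2-hydroxy-3,4,6-trimethoxyphenyl)propan-1-ol F3, with the aryl group as the large substituent.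
  - Intramolecular Mitsunobu etherification (PPh3, DIAD, THF, 0 °C) closes ring C with inversion at the carbinol carbon, and the route is rejoined at 10.
  - Its own weak spot is partial ionisation of the electron-rich benzylic carbinol during the Mitsunobu step.

**Step 6.**
- Hydride abstraction may compete at C2, which is a 3,4-dimethoxybenzylic position next to oxygen.
- The C4 cation may lose a proton from C3 and be dehydrogenated further towards a flavylium species.
- The para-dimethoxy ring A may be attacked oxidatively.
- Fallback: it sets out from 10. Pb(OAc)4 in benzene should acetoxylate C4 to give (2S)-2-(3,4-dimethoxyphenyl)-5,7,8-trimethoxychroman-4-yl acetate F4. Methanolysis (K2CO3, MeOH, 0 °C) then returns to the route at 11.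

**Step 4.**
- Over-reduction to the methylphenol can occur through quinone methide formation under the basic hydride conditions.
- Compound 7 can self-condense on concentration or on silica.
- Fallback: it sets out from 6. After reduction with NaBH4 in MeOH the crude solution is treated with PPTS, so that the quinone methide is captured by the solvent as 2-(methoxymethyl)-3,5,6-trimethoxyphenol F5, a storable benzylic ether. F5 replaces 7 in step 5, where the acid ionises it to 9 with loss of methanol, and the route is rejoined at 10.

## Further compounds

F1 | step 5 | (E)-1-(3,4-dimethoxyphenyl)-3-(2-hydroxy-3,4,6-trimethoxyphenyl)prop-2-en-1-one | COc1ccc(C(=O)/C=C/c2c(OC)cc(OC)c(OC)c2O)cc1OC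
F2 | step 5 | 1-(3,4-dimethoxyphenyl)-3-(2-hydroxy-3,4,6-trimethoxyphenyl)propan-1-one | COc1ccc(C(=O)CCc2c(OC)cc(OC)c(OC)c2O)cc1OC
F3 | step 5 | (R)-1-(3,4-dimethoxyphenyl)-3-(2-hydroxy-3,4,6-trimethoxyphenyl)propan-1-ol | COc1ccc([C@H](O)CCc2c(OC)cc(OC)c(OC)c2O)cc1OC
F4 | step 6 | (2S)-2-(3,4-dimethoxyphenyl)-5,7,8-trimethoxychroman-4-yl acetate, both C4 epimers | COc1ccc([C@@H]2CC(OC(C)=O)c3c(OC)cc(OC)c(OC)c3O2)cc1OC
F5 | step 4 | 2-(methoxymethyl)-3,5,6-trimethoxyphenol | COCc1c(OC)cc(OC)c(OC)c1O
A1 | alternative 1 | 1a-(3,4-dimethoxyphenyl)-3,4,6-trimethoxy-6b-(trimethylsilyloxy)-1a,6b-dihydro-1H-cyclopropa[b]benzofuran, enantiomer as drawn | COc1ccc(cc1OC)[C@@]23Oc4c(OC)c(OC)cc(OC)c4[C@]2(O[Si](C)(C)C)C3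
A2 | alternative 1 | 2-(3,4-dimethoxyphenyl)-4,6,7-trimethoxy-3-(trimethylsilyloxy)benzofuran | COc1ccc(cc1OC)-c1oc2c(OC)c(OC)cc(OC)c2c1O[Si](C)(C)C
A3 | alternative 1 | 2-(3,4-dimethoxyphenyl)-4,6,7-trimethoxybenzofuran-3(2H)-one | COc1ccc(cc1OC)C1Oc2c(OC)c(OC)cc(OC)c2C1=O
A4 | alternative 2 | (S)-2-(3,4-dimethoxyphenyl)-5,8-dihydroxy-7-methoxychroman-4-one | COc1ccc([C@@H]2CC(=O)c3c(O)cc(OC)c(O)c3O2)cc1OC
A5 | alternative 2 | (S)-1-(2,5-dihydroxy-4-methoxyphenyl)-3-(3,4-dimethoxyphenyl)-3-hydroxypropan-1-one | COc1ccc([C@@H](O)CC(=O)c2cc(O)c(OC)cc2O)cc1OC
A6 | alternative 2 | (S)-2-[3-(3,4-dimethoxyphenyl)-3-hydroxypropanoyl]-5-methoxy-1,4-benzoquinone | COc1ccc([C@@H](O)CC(=O)C2=CC(=O)C(OC)=CC2=O)cc1OC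
A7 | alternative 3 | 2-(3,4-dimethoxyphenyl)-5,7,8-trimethoxy-4H-chromen-4-one | COc1ccc(-c2cc(=O)c3c(OC)cc(OC)c(OC)c3o2)cc1OC
A8 | alternative 3 | 2-iodo-3,5,6-trimethoxyphenol | COc1cc(OC)c(I)c(O)c1OC
A9 | alternative 3 | 4-ethynyl-1,2-dimethoxybenzene | C#Cc1ccc(OC)c(OC)c1
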